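**Strategy.** The hydroazulene is cut at C3a–C8a and C6–C7 (azulene locants). This splits the seven-membered ring into an oxyallyl unit C7–C8–C8a (C8 carries the oxygen) and a diene C3a–C4–C5–C6, joined through C1–C2–C3 of the five-membered ring. A silyl-triflate-catalysed intramolecular (4+3) cycloaddition of an acyclic epoxy enol silane closes both rings at once. Stereospecific opening of the C1–C8a epoxide sets the quaternary C8a next to the C1 oxygen, and the compact transition state gives the cis ring fusion. The precursor is the triethylsilyl enol ether of a methyl epoxy ketone that carries an (E,E)-dienyl tertiary silyl ether, built from two Sharpless-derived fragments.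

Key step: step 12

Remark: C1–C8a are the azulene locants of the target (C1 CH–OH, C2 CH2, C3 C(OH)i-Pr, C3a ring-fusion CH, C4 and C8 the acyloxy carbons, C5 CH2, C6/C7 the epoxide, C8a the quaternary carbon) and are used for the same carbons in acyclic precursors; β is the face of the C8a methyl. Both tartrate esters, (S)-but-3-yn-2-ol, angelic acid and (E)-but-2-enyl(triphenyl)phosphonium chloride are taken as purchased.

**Step 1**
Reactants: 1 prop-2-yn-1-ol
Product: 2 3-methyl-2-methylidenebutan-1-ol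
Conditions: i-PrMgCl (3 equiv), CuI (10 mol%), THF, −10 °C to rt; aq NH4Cl
Reagents that add atoms: isopropylmagnesium chloride, CC(C)[Mg]Cl
Why: Copper-catalysed anti-carbomagnesiation of the propargylic magnesium alkoxide places the isopropyl group on the internal alkyne carbon through a five-membered chelate, and protonolysis gives the 2-substituted allylic alcohol (no stereocentre).

**Step 2**
Reactants: 2 3-methyl-2-methylidenebutan-1-ol
Product: 3 [(2R)-2-(propan-2-yl)oxiran-2-yl]methanol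
Conditions: Ti(Oi-Pr)4 (cat.), D-(−)-diisopropyl tartrate (cat.), t-BuOOH, 4 Å MS, CH2Cl2, −20 °C
Reagents that add atoms: tert-butyl hydroperoxide, CC(C)(C)OO
Why: Sharpless asymmetric epoxidation of a 2-substituted allylic alcohol, in which the D-(−)-tartrate catalyst should deliver oxygen to the face that gives the (R)-epoxide, the future C3 carbinol centre.

**Step 3**
Reactants: 4 (2S)-but-3-yn-2-ol
Product: 5 tert-butyl{[(2S)-but-3-yn-2-yl]oxy}dimethylsilane
Conditions: t-BuMe2SiCl, imidazole, CH2Cl2, 0 °C to rt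
Reagents that add atoms: tert-butyldimethylsilyl chloride, CC(C)(C)[Si](C)(C)Cl
Why: Standard silylation protects the propargylic alcohol so that the later alkenyl metal species are stable; the stereocentre is not touched.

**Step 4**
Reactants: 5 tert-butyl{[(2S)-but-3-yn-2-yl]oxy}dimethylsilane
Product: 7 tert-butyl{[(2S,3E)-4-iodo-3-methylbut-3-en-2-yl]oxy}dimethylsilane, via alkenylalane 6 (not isolated)
Conditions: Me3Al, Cp2ZrCl2, CH2Cl2, 0 °C to rt; then I2, THF, −30 °C
Reagents that add atoms: trimethylaluminium, C[Al](C)C; iodine, II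
Why: Negishi carboalumination adds Me–Al syn across the terminal alkyne with methyl on the internal carbon, and iodinolysis of the C–Al bond with retention gives the (E)-iodide.

**Step 5**
Reactants: 7 tert-butyl{[(2S,3E)-4-iodo-3-methylbut-3-en-2-yl]oxy}dimethylsilane; 3 [(2R)-2-(propan-2-yl)oxiran-2-yl]methanol
Product: 10 (2R,4E,6S)-6-[(tert-butyldimethylsilyl)oxy]-5-methyl-2-(propan-2-yl)hept-4-ene-1,2-diol, via alkenyllithium 8 (not isolated), via alkenylmagnesium bromide 9 (not isolated)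
Conditions: 7, t-BuLi (2 equiv), Et2O, −78 °C; MgBr2·OEt2; then 3 (pretreated with MeMgBr, THF, −20 °C), CuI (10 mol%), −20 to 0 °C; aq NH4Cl
Reagents that add atoms: none
Why: Iodine–lithium exchange and transmetalation keep the alkene geometry, and the copper-catalysed Grignard opening of the 2,2-disubstituted epoxide is an SN2 attack at its CH2 terminus, so the carbinol configuration from step 2 is carried over unchanged.

**Step 6**
Reactants: 10 (2R,4E,6S)-6-[(tert-butyldimethylsilyl)oxy]-5-methyl-2-(propan-2-yl)hept-4-ene-1,2-diol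
Product: 11 (2R,4E,6S)-6-[(tert-butyldimethylsilyl)oxy]-2-hydroxy-5-methyl-2-(propan-2-yl)hept-4-enal
Conditions: TEMPO (cat.), PhI(OAc)2, CH2Cl2, rt
Reagents that add atoms: none
Why: Oxoammonium (TEMPO) oxidation is selective for the primary alcohol; the tertiary alcohol cannot be oxidised and the α-carbon has no hydrogen to epimerise.

**Step 7**
Reactants: 11 (2R,4E,6S)-6-[(tert-butyldimethylsilyl)oxy]-2-hydroxy-5-methyl-2-(propan-2-yl)hept-4-enal
Product: 13 (2E,4E,6R,8E,10S)-10-[(tert-butyldimethylsilyl)oxy]-9-methyl-6-(propan-2-yl)undeca-2,4,8-trien-6-ol, via (4Z)-triene 12 (not isolated)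
Conditions: (E)-but-2-enyl(triphenyl)phosphonium chloride, n-BuLi (excess), THF, −78 °C to rt; then I2 (cat.), CH2Cl2, daylight, rt
Reagents that add atoms: (E)-but-2-enyl(triphenyl)phosphonium chloride, C/C=C/C[P+](c1ccccc1)(c1ccccc1)c1ccccc1.[Cl-]
Why: Wittig olefination with a semi-stabilised allylic ylide builds the diene, and iodine-catalysed equilibration should convert the (4Z) isomer into the thermodynamically preferred (2E,4E)-diene, since the Z form places the quaternary carbinol carbon against the propenyl group.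

**Step 8**
Reactants: 13 (2E,4E,6R,8E,10S)-10-[(tert-butyldimethylsilyl)oxy]-9-methyl-6-(propan-2-yl)undeca-2,4,8-trien-6-ol
Product: 14 (2S,3E,6R,7E,9E)-3-methyl-6-(propan-2-yl)undeca-3,7,9-triene-2,6-diol
Conditions: n-Bu4NF, THF, 0 °C to rt
Reagents that add atoms: none
Why: Fluoride-mediated desilylation frees the secondary allylic alcohol that directs the next step.

**Step 9**
Reactants: 14 (2S,3E,6R,7E,9E)-3-methyl-6-(propan-2-yl)undeca-3,7,9-triene-2,6-diol
Product: 15 (1S)-1-{(2S,3S)-3-[(2R,3E,5E)-2-hydroxy-2-(propan-2-yl)hepta-3,5-dien-1-yl]-2-methyloxiran-2-yl}ethan-1-ol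
Conditions: Ti(Oi-Pr)4 (1 equiv), L-(+)-diisopropyl tartrate (1.2 equiv), t-BuOOH, 4 Å MS, CH2Cl2, −20 °C
Reagents that add atoms: tert-butyl hydroperoxide, CC(C)(C)OO
Why: Sharpless asymmetric epoxidation in the matched sense: L-(+)-tartrate epoxidises the (S)-configured secondary allylic alcohol on the face that gives the erythro epoxide (future C1 and C8a), while the tertiary dienylic alcohol and the diene should not react.

**Step 10**
Reactants: 15 (1S)-1-{(2S,3S)-3-[(2R,3E,5E)-2-hydroxy-2-(propan-2-yl)hepta-3,5-dien-1-yl]-2-methyloxiran-2-yl}ethan-1-ol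
Product: 16 1-{(2R,3S)-3-[(2R,3E,5E)-2-hydroxy-2-(propan-2-yl)hepta-3,5-dien-1-yl]-2-methyloxiran-2-yl}ethan-1-one
Conditions: Dess–Martin periodinane, NaHCO3, CH2Cl2, 0 °C to rt
Reagents that add atoms: none
Why: Dess–Martin oxidation turns the relay carbinol into the methyl ketone under buffered conditions that leave the epoxide and the tertiary alcohol alone.

**Step 11**
Reactants: 16 1-{(2R,3S)-3-[(2R,3E,5E)-2-hydroxy-2-(propan-2-yl)hepta-3,5-dien-1-yl]-2-methyloxiran-2-yl}ethan-1-one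
Product: 17 triethyl[(1-{(2R,3S)-2-methyl-3-[(2R,3E,5E)-2-(propan-2-yl)-2-(triethylsilyloxy)hepta-3,5-dien-1-yl]oxiran-2-yl}ethenyl)oxy]silane
Conditions: Et3SiOTf (2.5 equiv), Et3N, CH2Cl2, −78 to 0 °C
Reagents that add atoms: triethylsilyl trifluoromethanesulfonate, CC[Si](CC)(CC)OS(=O)(=O)C(F)(F)F
Why: Amine-buffered soft enolisation gives the only possible enol silane (the other α-carbon is the quaternary epoxide carbon) and silylates the tertiary alcohol in the same operation.

**Step 12**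
Reactants: 17 triethyl[(1-{(2R,3S)-2-methyl-3-[(2R,3E,5E)-2-(propan-2-yl)-2-(triethylsilyloxy)hepta-3,5-dien-1-yl]oxiran-2-yl}ethenyl)oxy]silane
Product: 18 6α,8aβ-dimethyl-3β-(propan-2-yl)-1β,3α-bis(triethylsilyloxy)-1,2,3,3aβ,6,7-hexahydroazulen-8(8aH)-one
Conditions: Et3SiOTf (0.2 equiv), CH2Cl2, −78 °C; Et3N quench
Reagents that add atoms: none
Why: Et3SiOTf silylates the epoxide oxygen, the C8a–O bond ionises with help from the enol silane to a 2-silyloxyallyl cation (C7–C8–C8a) that is captured across the termini of the tethered diene (C3a–C6) in an asynchronous (4+3) cycloaddition, and the O-silylated ketone passes its silyl group on so that the silyl triflate turns over. The closest known reaction type is the silyl-triflate-catalysed intramolecular (4+3) cycloaddition of epoxy enol silanes that carry a diene on a three-atom tether. The five-membered ring closes by attack of C3a on the distal, tertiary epoxide carbon C8a (5-exo for the C3a=C4 π bond, formally 5-endo for the epoxide, allowed because C8a is an allyl-cation terminus), and the seven-membered ring closes through the second bond C6–C7 of the suprafacial (4+3) array. C8a is set by inversion at the (E)-configured epoxide (the diene enters anti to the leaving oxygen), so its methyl ends cis to the C1 silyloxy group; C3a is set by the compact arrangement in which C8 with its silyloxy group, not the C8a methyl, lies under the diene, which puts H-3a cis to that methyl (cis ring fusion); C6 follows from the (E,E)-diene geometry and is erased in step 13. The step needs diene capture to outrun ionisation of, or capture by, the tertiary dienylic silyl ether and needs (4+3) over (3+2) closure; the low temperature, the shielding of the C3 oxygen by its isopropyl and triethylsilyl groups, the accessible s-cis form of the (E,E)-diene and the methyl at C6 that stabilises charge at the distal diene terminus serve this end.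

**Step 13**
Reactants: 18 6α,8aβ-dimethyl-3β-(propan-2-yl)-1β,3α-bis(triethylsilyloxy)-1,2,3,3aβ,6,7-hexahydroazulen-8(8aH)-one
Product: 20 6,8aβ-dimethyl-3β-(propan-2-yl)-1β,3α-bis(triethylsilyloxy)-2,3,3aβ,8a-tetrahydroazulen-8(1H)-one, via trimethylsilyl dienol ether 19 (not isolated)
Conditions: LDA, Me3SiCl, THF, −78 °C; then Pd(OAc)2 (1.1 equiv), MeCN, rt
Reagents that add atoms: none
Why: Saegusa–Ito oxidation: the ketone can enolise only toward C7 because C8a is quaternary, and palladium diacetate dehydrogenates the silyl enol ether to the C6=C7 enone, which removes the C6 stereocentre.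

**Step 14**
Reactants: 20 6,8aβ-dimethyl-3β-(propan-2-yl)-1β,3α-bis(triethylsilyloxy)-2,3,3aβ,8a-tetrahydroazulen-8(1H)-one
Product: 21 4β,5β-epoxy-6,8aβ-dimethyl-3β-(propan-2-yl)-1β,3α-bis(triethylsilyloxy)-1,2,3,3aβ,4,5-hexahydroazulen-8(8aH)-one
Conditions: mCPBA, NaHCO3, CH2Cl2, 0 °C
Reagents that add atoms: 3-chloroperoxybenzoic acid, O=C(OO)c1cccc(Cl)c1
Why: Prilezhaev epoxidation takes the more electron-rich γ,δ-alkene of the dienone and should occur on the convex β face (that of H-3a), away from the five-membered ring and its 3α-silyloxy group under the other face, which sets the C4–O bond β.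

**Step 15**
Reactants: 21 4β,5β-epoxy-6,8aβ-dimethyl-3β-(propan-2-yl)-1β,3α-bis(triethylsilyloxy)-1,2,3,3aβ,4,5-hexahydroazulen-8(8aH)-one
Product: 22 4β-hydroxy-6,8aβ-dimethyl-3β-(propan-2-yl)-1β,3α-bis(triethylsilyloxy)-1,2,3,3aβ,4,5-hexahydroazulen-8(8aH)-one
Conditions: Pd2(dba)3·CHCl3 (cat.), n-Bu3P (cat.), HCO2H, Et3N, 1,4-dioxane, rt
Reagents that add atoms: none
Why: Tsuji-type palladium/formate hydrogenolysis of the alkenyl oxirane: zerovalent palladium opens the allylic C5–O bond and the formate-derived hydride is delivered to C5 of the π-allyl complex, which keeps the enone conjugated and leaves the C4 carbinol untouched.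

**Step 16**
Reactants: 22 4β-hydroxy-6,8aβ-dimethyl-3β-(propan-2-yl)-1β,3α-bis(triethylsilyloxy)-1,2,3,3aβ,4,5-hexahydroazulen-8(8aH)-one
Product: 23 4β-angeloyloxy-6,8aβ-dimethyl-3β-(propan-2-yl)-1β,3α-bis(triethylsilyloxy)-1,2,3,3aβ,4,5-hexahydroazulen-8(8aH)-one
Conditions: angelic acid, 2,4,6-trichlorobenzoyl chloride, Et3N, toluene, rt; then 22, toluene, 75 °C
Reagents that add atoms: angelic acid [(Z)-2-methylbut-2-enoic acid], C/C=C(/C)C(=O)O
Why: Yamaguchi-type esterification through the mixed 2,4,6-trichlorobenzoic anhydride acylates the hindered secondary alcohol without nucleophilic catalysis, which should avoid Z-to-E isomerisation of the angelate.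

**Step 17**
Reactants: 23 4β-angeloyloxy-6,8aβ-dimethyl-3β-(propan-2-yl)-1β,3α-bis(triethylsilyloxy)-1,2,3,3aβ,4,5-hexahydroazulen-8(8aH)-one
Product: 24 4β-angeloyloxy-8α-hydroxy-6,8aβ-dimethyl-3β-(propan-2-yl)-1β,3α-bis(triethylsilyloxy)-1,2,3,3aβ,4,5,8,8a-octahydroazulene
Conditions: NaBH4, CeCl3·7H2O, MeOH, −78 to −40 °C
Reagents that add atoms: none
Why: Luche reduction gives 1,2-addition only, and hydride should enter from the β face, anti to the pseudo-axial C8a–C1 bond of the five-membered ring (Felkin–Anh-type approach), giving the 8α-alcohol trans to the angular methyl; the angelate is not reduced.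

**Step 18**
Reactants: 24 4β-angeloyloxy-8α-hydroxy-6,8aβ-dimethyl-3β-(propan-2-yl)-1β,3α-bis(triethylsilyloxy)-1,2,3,3aβ,4,5,8,8a-octahydroazulene
Product: 25 4β-angeloyloxy-6α,7α-epoxy-8α-hydroxy-6β,8aβ-dimethyl-3β-(propan-2-yl)-1β,3α-bis(triethylsilyloxy)-3aβH-decahydroazulene
Conditions: VO(acac)2 (cat.), t-BuOOH, CH2Cl2, 0 °C to rt
Reagents that add atoms: tert-butyl hydroperoxide, CC(C)(C)OO
Why: Vanadium-catalysed hydroxyl-directed epoxidation delivers oxygen syn to the allylic 8α-hydroxyl, giving the 6α,7α-epoxide and hence the β-methyl at C6; the electron-poor angelate alkene has no directing group and should stay intact.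

**Step 19**
Reactants: 25 4β-angeloyloxy-6α,7α-epoxy-8α-hydroxy-6β,8aβ-dimethyl-3β-(propan-2-yl)-1β,3α-bis(triethylsilyloxy)-3aβH-decahydroazulene
Product: 26 4β,8α-bis(angeloyloxy)-6α,7α-epoxy-6β,8aβ-dimethyl-3β-(propan-2-yl)-1β,3α-bis(triethylsilyloxy)-3aβH-decahydroazulene
Conditions: angelic acid, 2,4,6-trichlorobenzoyl chloride, Et3N, toluene, rt; then 25, toluene, 80 °C
Reagents that add atoms: angelic acid [(Z)-2-methylbut-2-enoic acid], C/C=C(/C)C(=O)O
Why: The same Yamaguchi-type mixed-anhydride esterification acylates the neopentyl-type 8α-hydroxyl with retention of the angelate geometry; the silyl ethers keep the C1 and C3 oxygens out of the reaction.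

**Step 20**
Reactants: 26 4β,8α-bis(angeloyloxy)-6α,7α-epoxy-6β,8aβ-dimethyl-3β-(propan-2-yl)-1β,3α-bis(triethylsilyloxy)-3aβH-decahydroazulene
Product: 27 4β,8α-bis(angeloyloxy)-6α,7α-epoxy-6β,8aβ-dimethyl-3β-(propan-2-yl)-3aβH-decahydroazulene-1β,3α-diol (CNP0265715.3)
Conditions: HF·pyridine, pyridine, THF, 0 °C to rt
Reagents that add atoms: none
Why: Buffered fluoride desilylation cleaves both triethylsilyl ethers under weakly acidic conditions in which the epoxide and the angelates should survive and acyl migration is not promoted.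

**Compound list**

1 | prop-2-yn-1-ol | C#CCO | starting material
2 | 3-methyl-2-methylidenebutan-1-ol | C=C(CO)C(C)C | intermediate
3 | [(2R)-2-(propan-2-yl)oxiran-2-yl]methanol | OC[C@]1(C(C)C)CO1 | intermediate
4 | (2S)-but-3-yn-2-ol | C[C@H](O)C#C | starting material
5 | tert-butyl{[(2S)-but-3-yn-2-yl]oxy}dimethylsilane | C[C@H](O[Si](C)(C)C(C)(C)C)C#C | intermediate
6 | {(1E,3S)-3-[(tert-butyldimethylsilyl)oxy]-2-methylbut-1-en-1-yl}dimethylalumane (not isolated) | C[C@H](O[Si](C)(C)C(C)(C)C)/C(C)=C/[Al](C)C | intermediate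
7 | tert-butyl{[(2S,3E)-4-iodo-3-methylbut-3-en-2-yl]oxy}dimethylsilane | C[C@H](O[Si](C)(C)C(C)(C)C)/C(C)=C/I | intermediate
8 | {(1E,3S)-3-[(tert-butyldimethylsilyl)oxy]-2-methylbut-1-en-1-yl}lithium (not isolated) | C[C@H](O[Si](C)(C)C(C)(C)C)/C(C)=C/[Li] | intermediate
9 | {(1E,3S)-3-[(tert-butyldimethylsilyl)oxy]-2-methylbut-1-en-1-yl}magnesium bromide (not isolated) | C[C@H](O[Si](C)(C)C(C)(C)C)/C(C)=C/[Mg]Br | intermediate
10 | (2R,4E,6S)-6-[(tert-butyldimethylsilyl)oxy]-5-methyl-2-(propan-2-yl)hept-4-ene-1,2-diol | C[C@H](O[Si](C)(C)C(C)(C)C)/C(C)=C/C[C@@](O)(C(C)C)CO | intermediate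
11 | (2R,4E,6S)-6-[(tert-butyldimethylsilyl)oxy]-2-hydroxy-5-methyl-2-(propan-2-yl)hept-4-enal | C[C@H](O[Si](C)(C)C(C)(C)C)/C(C)=C/C[C@@](O)(C(C)C)C=O | intermediate
12 | (2E,4Z,6R,8E,10S)-10-[(tert-butyldimethylsilyl)oxy]-9-methyl-6-(propan-2-yl)undeca-2,4,8-trien-6-ol (not isolated) | C[C@H](O[Si](C)(C)C(C)(C)C)/C(C)=C/C[C@@](O)(C(C)C)/C=C\C=C\C | intermediate
13 | (2E,4E,6R,8E,10S)-10-[(tert-butyldimethylsilyl)oxy]-9-methyl-6-(propan-2-yl)undeca-2,4,8-trien-6-ol | C[C@H](O[Si](C)(C)C(C)(C)C)/C(C)=C/C[C@@](O)(C(C)C)/C=C/C=C/C | intermediate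
14 | (2S,3E,6R,7E,9E)-3-methyl-6-(propan-2-yl)undeca-3,7,9-triene-2,6-diol | C[C@H](O)/C(C)=C/C[C@@](O)(C(C)C)/C=C/C=C/C | intermediate
15 | (1S)-1-{(2S,3S)-3-[(2R,3E,5E)-2-hydroxy-2-(propan-2-yl)hepta-3,5-dien-1-yl]-2-methyloxiran-2-yl}ethan-1-ol | C[C@H](O)[C@]1(C)O[C@H]1C[C@@](O)(C(C)C)/C=C/C=C/C | intermediate
16 | 1-{(2R,3S)-3-[(2R,3E,5E)-2-hydroxy-2-(propan-2-yl)hepta-3,5-dien-1-yl]-2-methyloxiran-2-yl}ethan-1-one | CC(=O)[C@]1(C)O[C@H]1C[C@@](O)(C(C)C)/C=C/C=C/C | intermediate
17 | triethyl[(1-{(2R,3S)-2-methyl-3-[(2R,3E,5E)-2-(propan-2-yl)-2-(triethylsilyloxy)hepta-3,5-dien-1-yl]oxiran-2-yl}ethenyl)oxy]silane | C=C(O[Si](CC)(CC)CC)[C@]1(C)O[C@H]1C[C@@](O[Si](CC)(CC)CC)(C(C)C)/C=C/C=C/C | intermediate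
18 | 6α,8aβ-dimethyl-3β-(propan-2-yl)-1β,3α-bis(triethylsilyloxy)-1,2,3,3aβ,6,7-hexahydroazulen-8(8aH)-one (cis-fused) | C1=C[C@H](C)CC(=O)[C@@]2(C)[C@@H]1[C@](O[Si](CC)(CC)CC)(C(C)C)C[C@@H]2O[Si](CC)(CC)CC | intermediate
19 | 6α,8aβ-dimethyl-3β-(propan-2-yl)-1β,3α-bis(triethylsilyloxy)-8-(trimethylsilyloxy)-1,2,3,3aβ,6,8a-hexahydroazulene (not isolated) | C1=C[C@H](C)C=C(O[Si](C)(C)C)[C@@]2(C)[C@@H]1[C@](O[Si](CC)(CC)CC)(C(C)C)C[C@@H]2O[Si](CC)(CC)CC | intermediate
20 | 6,8aβ-dimethyl-3β-(propan-2-yl)-1β,3α-bis(triethylsilyloxy)-2,3,3aβ,8a-tetrahydroazulen-8(1H)-one | C1=CC(C)=CC(=O)[C@@]2(C)[C@@H]1[C@](O[Si](CC)(CC)CC)(C(C)C)C[C@@H]2O[Si](CC)(CC)CC | intermediate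
21 | 4β,5β-epoxy-6,8aβ-dimethyl-3β-(propan-2-yl)-1β,3α-bis(triethylsilyloxy)-1,2,3,3aβ,4,5-hexahydroazulen-8(8aH)-one | [C@@H]13O[C@H]3C(C)=CC(=O)[C@@]2(C)[C@@H]1[C@](O[Si](CC)(CC)CC)(C(C)C)C[C@@H]2O[Si](CC)(CC)CC | intermediate
22 | 4β-hydroxy-6,8aβ-dimethyl-3β-(propan-2-yl)-1β,3α-bis(triethylsilyloxy)-1,2,3,3aβ,4,5-hexahydroazulen-8(8aH)-one | O[C@H]1CC(C)=CC(=O)[C@@]2(C)[C@@H]1[C@](O[Si](CC)(CC)CC)(C(C)C)C[C@@H]2O[Si](CC)(CC)CC | intermediate
23 | 4β-angeloyloxy-6,8aβ-dimethyl-3β-(propan-2-yl)-1β,3α-bis(triethylsilyloxy)-1,2,3,3aβ,4,5-hexahydroazulen-8(8aH)-one | C/C=C(/C)C(=O)O[C@H]1CC(C)=CC(=O)[C@@]2(C)[C@@H]1[C@](O[Si](CC)(CC)CC)(C(C)C)C[C@@H]2O[Si](CC)(CC)CC | intermediate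
24 | 4β-angeloyloxy-8α-hydroxy-6,8aβ-dimethyl-3β-(propan-2-yl)-1β,3α-bis(triethylsilyloxy)-1,2,3,3aβ,4,5,8,8a-octahydroazulene | C/C=C(/C)C(=O)O[C@H]1CC(C)=C[C@H](O)[C@@]2(C)[C@@H]1[C@](O[Si](CC)(CC)CC)(C(C)C)C[C@@H]2O[Si](CC)(CC)CC | intermediate
25 | 4β-angeloyloxy-6α,7α-epoxy-8α-hydroxy-6β,8aβ-dimethyl-3β-(propan-2-yl)-1β,3α-bis(triethylsilyloxy)-3aβH-decahydroazulene | C/C=C(/C)C(=O)O[C@H]1C[C@]2(C)O[C@@H]2[C@H](O)[C@@]2(C)[C@@H]1[C@](O[Si](CC)(CC)CC)(C(C)C)C[C@@H]2O[Si](CC)(CC)CC | intermediate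
26 | 4β,8α-bis(angeloyloxy)-6α,7α-epoxy-6β,8aβ-dimethyl-3β-(propan-2-yl)-1β,3α-bis(triethylsilyloxy)-3aβH-decahydroazulene | C/C=C(/C)C(=O)O[C@H]1C[C@]2(C)O[C@@H]2[C@H](OC(=O)/C(C)=C\C)[C@@]2(C)[C@@H]1[C@](O[Si](CC)(CC)CC)(C(C)C)C[C@@H]2O[Si](CC)(CC)CC | intermediate
27 | 4β,8α-bis(angeloyloxy)-6α,7α-epoxy-6β,8aβ-dimethyl-3β-(propan-2-yl)-3aβH-decahydroazulene-1β,3α-diol (CNP0265715.3) | C/C=C(/C)C(=O)O[C@H]1C[C@]2(C)O[C@@H]2[C@H](OC(=O)/C(C)=C\C)[C@@]2(C)[C@@H]1[C@](O)(C(C)C)C[C@@H]2O | target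

**Step count and risks**

Total step count: 20. Longest linear sequence: 18 steps (steps 1, 2 and 5–20; the branch of steps 3 and 4 joins at step 5 and gives the same length).

Steps most likely to fail:

1. Step 12. The silyl triflate may ionise the tertiary dienylic silyl ether, that ether oxygen may capture the activated epoxide, or the cation may close by (3+2) instead of (4+3); the extended transition state would also give the trans ring fusion. Fallback (oxyallyl cation made without a Lewis acid; sets out from 16, returns at 18): SmI2 in THF–MeOH at −90 °C cleaves the C8a–O bond of the epoxy ketone to the β-hydroxy ketone (4S,6R,7E,9E)-4,6-dihydroxy-3-methyl-6-(propan-2-yl)undeca-7,9-dien-2-one F1, in which the C1 carbinol is kept and the now epimeric C8a is of no consequence. Et3SiOTf and 2,6-lutidine give the bis(triethylsilyl) ether F2. LDA at −78 °C followed by TsCl chlorinates the kinetic methyl enolate to the chloromethyl ketone F3. Et3N in 2,2,2-trifluoroethanol then ionises the enol of the α-chloro ketone to the oxyallyl cation, which is trapped by the tethered diene in a base-mediated intramolecular (4+3) cycloaddition to give 18. In this variant C8a is set by facial selection next to the C1 silyloxy centre instead of by inversion.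

2. Step 14. Facial selectivity may be poor, with the peracid attacking the dienone from the α face. Fallback (configuration at C4 set by SN2 inversion instead of by facial selection; sets out from 20, returns at 23): the 4α,5α-epoxide F4 is taken through the same palladium/formate hydrogenolysis as in step 15 to the 4α-alcohol F5, and Mitsunobu esterification with angelic acid (PPh3, diisopropyl azodicarboxylate, toluene, 0 °C to rt) inverts C4 and gives the 4β-angelate 23 directly.

3. Step 18. Oxygen transfer to the hindered α face may be slow, or the epoxidation may occur undirected on the β face. Fallback (epoxide built by anti-addition and ring closure instead of directed oxygen transfer; sets out from 24, returns at 26): 24 is first acylated under the conditions of step 19 to the bis(angelate) F6. NBS in aqueous 1,2-dimethoxyethane gives the bromohydrin F7 (bromonium ion on the open β face, water at the tertiary C6 from the α face). DBU in CH2Cl2 closes the 6α,7α-epoxide by displacement of the 7β-bromide, which gives 26.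

**Further compounds**

F1 | step 12 | (4S,6R,7E,9E)-4,6-dihydroxy-3-methyl-6-(propan-2-yl)undeca-7,9-dien-2-one (C3 epimers) | CC(=O)C(C)[C@@H](O)C[C@@](O)(C(C)C)/C=C/C=C/C
F2 | step 12 | (4S,6R,7E,9E)-3-methyl-6-(propan-2-yl)-4,6-bis(triethylsilyloxy)undeca-7,9-dien-2-one (C3 epimers) | CC(=O)C(C)[C@@H](O[Si](CC)(CC)CC)C[C@@](O[Si](CC)(CC)CC)(C(C)C)/C=C/C=C/C
F3 | step 12 | (4S,6R,7E,9E)-1-chloro-3-methyl-6-(propan-2-yl)-4,6-bis(triethylsilyloxy)undeca-7,9-dien-2-one (C3 epimers) | ClCC(=O)C(C)[C@@H](O[Si](CC)(CC)CC)C[C@@](O[Si](CC)(CC)CC)(C(C)C)/C=C/C=C/C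
F4 | step 14 | 4α,5α-epoxy-6,8aβ-dimethyl-3β-(propan-2-yl)-1β,3α-bis(triethylsilyloxy)-1,2,3,3aβ,4,5-hexahydroazulen-8(8aH)-one | [C@H]13O[C@@H]3C(C)=CC(=O)[C@@]2(C)[C@@H]1[C@](O[Si](CC)(CC)CC)(C(C)C)C[C@@H]2O[Si](CC)(CC)CC
F5 | step 14 | 4α-hydroxy-6,8aβ-dimethyl-3β-(propan-2-yl)-1β,3α-bis(triethylsilyloxy)-1,2,3,3aβ,4,5-hexahydroazulen-8(8aH)-one | O[C@@H]1CC(C)=CC(=O)[C@@]2(C)[C@@H]1[C@](O[Si](CC)(CC)CC)(C(C)C)C[C@@H]2O[Si](CC)(CC)CC
F6 | step 18 | 4β,8α-bis(angeloyloxy)-6,8aβ-dimethyl-3β-(propan-2-yl)-1β,3α-bis(triethylsilyloxy)-1,2,3,3aβ,4,5,8,8a-octahydroazulene | C/C=C(/C)C(=O)O[C@H]1CC(C)=C[C@H](OC(=O)/C(C)=C\C)[C@@]2(C)[C@@H]1[C@](O[Si](CC)(CC)CC)(C(C)C)C[C@@H]2O[Si](CC)(CC)CC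
F7 | step 18 | 4β,8α-bis(angeloyloxy)-7β-bromo-6α-hydroxy-6β,8aβ-dimethyl-3β-(propan-2-yl)-1β,3α-bis(triethylsilyloxy)-3aβH-decahydroazulene | C/C=C(/C)C(=O)O[C@H]1C[C@](C)(O)[C@@H](Br)[C@H](OC(=O)/C(C)=C\C)[C@@]2(C)[C@@H]1[C@](O[Si](CC)(CC)CC)(C(C)C)C[C@@H]2O[Si](CC)(CC)CC
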